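Assumptions: with CIP order syncarpyl > aryl > iPr > H, both stereocentres in the SMILES are R, so the target is the C2-symmetric, non-meso isomer. The enol tautomer is drawn as given. C* denotes the methine stereocentre and primed numbers refer to the syncarpic ring. Compound numbers are assigned in the forward route.

## Retrosynthetic overview
1. Last step: cut each syncarpic ring at C1′–C2′ and C5′–C6′. This gives an angular bis(4-isopropyl-dihydrocoumarin) plus 2 × 2,2,4,4-tetramethylcyclobutane-1,3-dione. The annulation also frees the phenols, so no end-game deprotection is needed.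
2. The bis-lactone comes from Friedel–Crafts hexanoylation and O-demethylation/lactonisation of a C2-symmetric bis(3-aryl-4-methylpentanoate).
3. The C*–CH2 bond (future C*–C6′) comes from a photochemical Wolff 1,2-shift of C*, with retention, in a bis(diazoketone).
4. The C*–aryl bond comes from a photochemical 1,2-aryl migration, with inversion, in a bis(α-chloro ketone). That ketone is 1,3,5-trimethoxybenzene plus 2 × D-valine-derived chloro acid, so both stereocentres are the valine α-carbon.
5. Ring order: the arene is bought, the two δ-lactone rings form in step 6, and both syncarpic rings form together in step 7. The route is two-directional throughout.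

## Route

**Step 1**
Reactants: 1 D-valine
Product: 2 (R)-2-chloro-3-methylbutanoic acid
Conditions: NaNO2, 5 M HCl, 0 °C → rt
Reagents that add atoms: hydrochloric acid, Cl
Why: Diazotisation of an α-amino acid proceeds through the α-lactone (double inversion), so chloride replaces nitrogen with net retention and the purchased stereocentre is kept as R.

**Step 2**
Reactants: 2 (2.4 equiv); 3 1,3,5-trimethoxybenzene
Product: 4 (2R,2′R)-1,1′-(2,4,6-trimethoxybenzene-1,3-diyl)bis(2-chloro-3-methylbutan-1-one)
Conditions: (COCl)2, cat. DMF, CH2Cl2, rt (crude acid chloride); then 3, SnCl4, CH2Cl2, −20 °C → rt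
Reagents that add atoms: none (all atoms come from 2 and 3)
Why: This is a double Friedel–Crafts acylation; the first acyl group is twisted out of conjugation by its two ortho-OMe groups (as in diacylation of mesitylene), so the ring stays reactive enough for a second acylation, and C* is untouched under non-basic conditions.

**Step 3**
Reactants: 4
Product: 5 (2R,2′R)-2,2′-(2,4,6-trimethoxybenzene-1,3-diyl)bis(3-methylbutanoic acid)
Conditions: hν (λ ≥ 300 nm, Pyrex or flow), acetone/H2O 4:1, propylene oxide (HCl scavenger), 15 °C
Reagents that add atoms: water, O
Why: In this photo-Favorskii-type 1,2-aryl migration of an α-chloro aryl ketone, excitation breaks C–Cl while the electron-rich ring, held orthogonal to C=O by the ortho-OMe groups (the geometry needed for bridging), attacks C* anti to chloride and water opens the bridged acyl intermediate, so each C*–aryl bond forms with inversion (R chloride → R acid because the priorities change), any leakage shows up mainly as the separable meso diacid and so raises the ee of the C2 isomer, and the product does not absorb above 300 nm.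

**Step 4**
Reactants: 5; 6 (trimethylsilyl)diazomethane
Product: 7 (3R,3′R)-3,3′-(2,4,6-trimethoxybenzene-1,3-diyl)bis(1-diazo-4-methylpentan-2-one)
Conditions: 1-chloro-N,N,2-trimethylpropenylamine, CH2Cl2, 0 °C; then 6 (6 equiv), CaO, THF/MeCN, 0 °C → rt (C-desilylation on work-up)
Reagents that add atoms: (trimethylsilyl)diazomethane, C[Si](C)(C)C=[N+]=[N-]
Why: This is Arndt–Eistert acylation of a diazoalkane; neutral acid-chloride formation and an insoluble HCl scavenger instead of an amine avoid the aryl-ketene pathway, so the α-aryl stereocentre is not epimerised.

**Step 5**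
Reactants: 7
Product: 8 dimethyl (3R,3′R)-3,3′-(2,4,6-trimethoxybenzene-1,3-diyl)bis(4-methylpentanoate)
Conditions: hν (365 nm LED), MeOH, rt
Reagents that add atoms: methanol, CO
Why: In the photochemical Wolff rearrangement C* migrates from the carbonyl carbon to the carbene carbon with retention, forming the future C*–C6′ bond, and the ketene is trapped by methanol, while the arene is transparent at 365 nm.

**Step 6**
Reactants: 8; 9 hexanoyl chloride
Product: 10 (4R,10R)-6-hexanoyl-5-hydroxy-4,10-di(propan-2-yl)-3,4,9,10-tetrahydro-2H,8H-pyrano[2,3-f]chromene-2,8-dione (a regioisomeric bis-lactone would converge in step 7)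
Conditions: 9, AlCl3, CH2Cl2, 0 °C; then BBr3, −78 °C → rt; aq. HCl work-up (one flask)
Reagents that add atoms: hexanoyl chloride, CCCCCC(=O)Cl
Why: Friedel–Crafts acylation can only occur at the single free, doubly ortho-activated position, BBr3 ether cleavage then frees the phenols and the crowded arms lactonise spontaneously, leaving free the OH that is hydrogen-bonded to the ketone, and C* (β to the ester, with no ionisable group) is configurationally safe here.

**Step 7**
Reactants: 10; 11 2,2,4,4-tetramethylcyclobutane-1,3-dione (2.6 equiv)
Product: 12 myrtucommulone F, (R,R)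
Conditions: 10, NaHMDS (3.1 equiv), THF/DMPU, −78 °C; then premixed 11/NaOMe (2.4 equiv, THF, 0 °C, 30 min); −78 → 0 °C; cold 1 M HCl
Reagents that add atoms: 2,2,4,4-tetramethylcyclobutane-1,3-dione, CC1(C)C(=O)C(C)(C)C1=O
Why: Proposed new method: a methoxide-shuttled lactone-to-β-triketone ring exchange in which NaOMe opens strained 11 to the tertiary enolate MeO2C–CMe2–CO–CMe2(−), NaHMDS turns each aryl-ester lactone into its enolate/ketene–phenoxide (E1cB), the tertiary enolate C-acylates at the former lactone carbonyl (C1′–C2′ bond, phenoxide released), and the resulting C6′ enolate closes onto the methyl ester (Dieckmann, C5′–C6′ bond), expelling methoxide; the acidic triketone enolate is the thermodynamic sink and also drains any O-acylated material, the net change is 10 + 2 × 11 = 12 with no atoms lost, C* is a spectator (not acidic; kept ≤ 0 °C to prevent retro-Michael), and the closest known reactions are the alkoxide-catalysed union of dimethylketene dimer with a ketene to give hexamethylcyclohexane-1,3,5-trione and crossed-Claisen/Dieckmann syntheses of β-triketones.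

## Compound list
1 | D-valine | CC(C)[C@@H](N)C(=O)O | starting material
2 | (R)-2-chloro-3-methylbutanoic acid | CC(C)[C@@H](Cl)C(=O)O | intermediate
3 | 1,3,5-trimethoxybenzene | COc1cc(OC)cc(OC)c1 | starting material
4 | (2R,2′R)-1,1′-(2,4,6-trimethoxybenzene-1,3-diyl)bis(2-chloro-3-methylbutan-1-one) | COc1cc(OC)c(C(=O)[C@H](Cl)C(C)C)c(OC)c1C(=O)[C@H](Cl)C(C)C | intermediate
5 | (2R,2′R)-2,2′-(2,4,6-trimethoxybenzene-1,3-diyl)bis(3-methylbutanoic acid) | COc1cc(OC)c([C@H](C(=O)O)C(C)C)c(OC)c1[C@H](C(=O)O)C(C)C | intermediate
6 | (trimethylsilyl)diazomethane | C[Si](C)(C)C=[N+]=[N-] | starting material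
7 | (3R,3′R)-3,3′-(2,4,6-trimethoxybenzene-1,3-diyl)bis(1-diazo-4-methylpentan-2-one) | COc1cc(OC)c([C@H](C(=O)C=[N+]=[N-])C(C)C)c(OC)c1[C@H](C(=O)C=[N+]=[N-])C(C)C | intermediate
8 | dimethyl (3R,3′R)-3,3′-(2,4,6-trimethoxybenzene-1,3-diyl)bis(4-methylpentanoate) | COc1cc(OC)c([C@H](CC(=O)OC)C(C)C)c(OC)c1[C@H](CC(=O)OC)C(C)C | intermediate
9 | hexanoyl chloride | CCCCCC(=O)Cl | starting material
10 | (4R,10R)-6-hexanoyl-5-hydroxy-4,10-diisopropyl-3,4,9,10-tetrahydro-2H,8H-pyrano[2,3-f]chromene-2,8-dione | CCCCCC(=O)c1c(O)c2[C@@H](C(C)C)CC(=O)Oc2c3[C@@H](C(C)C)CC(=O)Oc13 | intermediate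
11 | 2,2,4,4-tetramethylcyclobutane-1,3-dione | CC1(C)C(=O)C(C)(C)C1=O | starting material
12 | myrtucommulone F (R,R) | CCCCCC(=O)c1c(O)c([C@H](C2=C(O)C(C)(C)C(=O)C(C)(C)C2=O)C(C)C)c(O)c([C@H](C2=C(O)C(C)(C)C(=O)C(C)(C)C2=O)C(C)C)c1O | target

## Totals and risks
Total steps: 7. Longest linear sequence: 7, from D-valine.

**1. Step 7 (proposed new step)**
- Risks: O- versus C-acylation by the hindered tertiary enolate, sluggish reaction of the second arm on a polyanion, and retro-Michael epimerisation of the product if the mixture is warmed.
- Fallback (known chemistry): build the rings stepwise from 8.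
  - Saponify 8 and form the bis(acid chloride).
  - C-acylate the pre-formed lithium enolate of methyl 2,2,4-trimethyl-3-oxopentanoate (made from 11 with NaOMe/MeOH). This is a classical crossed Claisen.
  - Close both rings in a separate NaOMe Dieckmann step.
  - Carry out the Friedel–Crafts hexanoylation and BBr3 demethylation afterwards.

**2. Step 3**
- Risks: incomplete chirality transfer through a free radical or ion pair, ortho-OMe participation giving 2-isopropylbenzofuran-3-ones, and loss of CO from the bridged intermediate.
- Fallback: form the C*–aryl bond in the ground state. Convert 4 to its bis(dimethyl ketal) and run the ZnBr2- or Ag(I)-promoted stereoinvertive 1,2-aryl shift used for profens from lactate-derived ketones. This gives the dimethyl ester of 5.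

**3. Step 2**
- Risks: the second acylation may stall, or the Lewis acid may cleave an ortho-OMe and the resulting phenol may close onto the C–Cl carbon.
- Fallback: replace the two-directional plan with an iterative one.
  - Mono-acylate 3.
  - Photo-rearrange in MeOH to the α-aryl ester, which re-activates the ring.
  - Acylate again and photo-rearrange again.
  - This costs two extra steps, but every acylation then takes place on an electron-rich ring.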